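The readings come from a simulation on assumed constants, noise included.

Temperature was what separated this week's flasks, so I wanted a rate I could carry along the temperature axis from the two earlier runs.

| flask | starting material | partner | free catalyst | added ligand | temperature | remark | time |
|---|---|---|---|---|---|---|---|
| eta | 20 mM | 50 mM | 1 mM | 0.26 mM | 42 °C | run made earlier |  |
| epsilon | 20 mM | 50 mM | 1 mM | 1 mM | 70 °C | run made earlier |  |
| Wednesday's | 20 mM | 50.0 mM | 1.0 mM | 0.51 mM | 60 °C |  | 40 h |
| Thursday's | 20 mM | 50.0 mM | 1.0 mM | 0.51 mM | 80 °C |  | 40 h |
| Monday's | 20 mM | 50.0 mM | 1.0 mM | 0.51 mM | 40 °C |  | 40 h |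
| Sunday's | 20 mM | 50.0 mM | 1.0 mM | 0.51 mM | 45 °C |  | 40 h |
| Saturday's | 20 mM | 50.0 mM | 1.0 mM | 0.51 mM | 30 °C |  | 40 h |

| run | time / h | target / % |
|---|---|---|
| eta | 8.00 | 15.3 |
| eta | 15.0 | 29.2 |
| eta | 30.0 | 52.9 |
| eta | 50.0 | 75.4 |
| eta | 96.0 | 96.9 |
| epsilon | 2.00 | 14.9 |
| epsilon | 4.00 | 25.9 |
| epsilon | 8.00 | 44.4 |
| epsilon | 12.0 | 56.6 |
| epsilon | 25.0 | 81.2 |

(each reading ± 0.5 percentage points)

- all flasks from highest to lowest amount of target, in percent of the starting material charged, at 40 h (Wednesday's / Thursday's / Monday's / Sunday's / Saturday's)
- the amount of target, in percent of the starting material charged of the flask you put first, at 40 h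
- the amount of target, in percent of the starting material charged of the flask you put last, at 40 h



I asked first about the end. The partner was charged at 2.50 times the starting material, which made the starting material the limiting reagent, and eta had reached 96.9% target at 96.0 h. So I took near-complete conversion as the end state and asked how fast it was approached.

My measure was the apparent first-order constant: the logarithm of the starting material charged over the part not yet turned into target, divided by the time, as on a conversion plot. The first readings gave 0.0208 /h for eta at 42 °C and 0.0807 /h for epsilon at 70 °C. Read as an Arrhenius pair, although the two runs differed in ligand as well as temperature, these gave an apparent activation energy of 43.6 kJ/mol. That took eta's constant down to 0.0107 /h at 30 °C, which, with eta's ligand charge, meant 34.8% target at 40 h.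

The weak link was the ligand, because Saturday's held nearly twice eta's charge. I guessed that each ligand took one catalyst out of work, which left Saturday's 0.662 of eta's working catalyst. It was a rough guess, since epsilon had ligand equal to catalyst and still made target. This gave my working constant, the apparent first-order constant for Saturday's, of 0.00711 /h, and so 24.8% target.

The forecast gave Thursday's > Wednesday's > Sunday's > Monday's > Saturday's, with 96% first and 37% last, which is more than my figure for Saturday's. Its ground for the order was “Hotter flasks should simply lead”.

The flasks gave Thursday's > Wednesday's > Sunday's > Monday's > Saturday's, with >99.9% in Thursday's and 16.1% in Saturday's.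

    starting material + free catalyst → catalyst intermediate A (k = 520 /M/h, Ea = 65.0 kJ/mol)
    partner + catalyst intermediate A ⇌ catalyst intermediate B (K = 25.0 /M, k = 260 /M/h, Ea = 53.0 kJ/mol, ΔH = 5.00 kJ/mol)
    catalyst intermediate B → free catalyst + target (k = 10.0 /h, Ea = 88.0 kJ/mol)
    free catalyst + added ligand ⇌ idle complex, settled at all times (K = 48000 /M, ΔH = −35.0 kJ/mol)
    free catalyst ⇌ dormant form (K = 8.30, k = 0.130 /h, Ea = 105 kJ/mol, ΔH = −56.0 kJ/mol)
    (constants at 60 °C)

In Saturday's at 40.0 h, catalyst intermediate A had a half-life of 0.38 h by the forward rate of its step with partner, far shorter than the run, and the rate of its making over that of its using up, each step taken net, stood at 0.998. Saturday's last step had half of its turnover behind it by 20.1 h, and Saturday's average constant read 0.00438 /h against my 0.00711 /h. Saturday's repeated at 45 °C takes my working constant to 0.0161 /h, hence 47.4% target. That flask gave 60.0%, more than reckoned.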